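**Plan**

Locants (drimane type): ring A = C1–C5 and C10 (gem-dimethyl on C4, angular methyl on C10); ring B = C5–C10 (methyl on C8); C11 = the chloro(aryl) carbon on C9.
Cuts: C8–CH3 back to a C8 ketone; C6–C7 (ring B) to an α-chloro ketone (C7–Cl, C8=O) facing the exocyclic methylene C5=C6 of ring A; C7–C8 to an ester; C11–Cl via C11–OTf to a β-keto ester; C9–C11 by aldol; C9–C10 by allylation of 2,2,6-trimethylcyclohexanone.
Forward: ring A first (C10, then C6 as =CH2), arene joined through C9–C11, tetrasubstituted chloroalkene fixed, ring B closed last at C6–C7 by a 6-endo radical cyclization.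
Enabling feature: C6, the CH2 terminus of the C5=C6 alkene on ring A, lies six atoms from C7 and is the only alkene carbon that C7 can reach (C5 is walled in by quaternary C4 and C10); C7 (alpha to the C8 carbonyl) and C6 are both donor carbons, so they are joined through the electrophilic α-keto radical.
Stereochemistry: C10 from the chiral PHOX–palladium catalyst; C9=C11 geometry from a lithium chelate of the β-keto ester (oxygen cis to the ester, kept on exchange for chlorine); C5 from hydrogen transfer anti to the axial methyls in the key step; C8 from diimide on the α face.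

Key step: step 12

Assumption: the allylation is taken to follow the usual ligand–product correlation, the (R)-ligand giving (R)-5; with the opposite sense the (S)-ligand would be used.

Step 1
Reactants: 1 2,2,6-trimethylcyclohexan-1-one; 2 allyl chloroformate
Product: 4 prop-2-en-1-yl 2,6,6-trimethylcyclohex-1-en-1-yl carbonate, via lithium enolate 3 (not isolated)
Conditions: LiN(SiMe3)2, THF, 0 °C to rt; then 2, −78 °C
Reagents that add atoms: none
Why: O-acylation of a lithium enolate by a chloroformate (enol carbonate formation); the ketone has a single α-hydrogen, so only one enolate can form, and its stereocentre is erased, so racemic 1 serves.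

Step 2
Reactants: 4 prop-2-en-1-yl 2,6,6-trimethylcyclohex-1-en-1-yl carbonate
Product: 5 (2R)-2,6,6-trimethyl-2-(prop-2-en-1-yl)cyclohexan-1-one
Conditions: Pd2(dba)3 (dba = dibenzylideneacetone, 2.5 mol %), (R)-t-BuPHOX (6 mol %), THF, 25 °C
Reagents that add atoms: none
Why: Decarboxylative asymmetric allylic alkylation (Tsuji allylation): zerovalent palladium ionises the allyl carbonate, CO2 is lost and the enolate–allyl pair recombines at carbon inside the chiral pocket of the PHOX ligand, which selects the enolate face and sets the quaternary centre C10.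

Step 3
Reactants: 5 (2R)-2,6,6-trimethyl-2-(prop-2-en-1-yl)cyclohexan-1-one
Product: 6 methyl 2-[(1R)-1,3,3-trimethyl-2-oxocyclohexyl]acetate
Conditions: O3, NaOH (2.5 M in MeOH), CH2Cl2, −78 °C
Reagents that add atoms: ozone, [O-][O+]=O; methanol, CO
Why: Oxidative ozonolysis in basic methanol: the carbonyl oxide and aldehyde from the terminal alkene are captured by methanol and taken on to the methyl ester in the same flask, while the ketone, which has no α-hydrogen, is inert.

Step 4
Reactants: 6 methyl 2-[(1R)-1,3,3-trimethyl-2-oxocyclohexyl]acetate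
Product: 7 methyl 2-[(1R)-1,3,3-trimethyl-2-methylidenecyclohexyl]acetate
Conditions: Zn, CH2Br2, TiCl4, THF/CH2Cl2, 0 °C to rt
Reagents that add atoms: dibromomethane, BrCBr
Why: Takai–Lombardo methylenation: the small, non-basic zinc/titanium methylene reagent olefinates ketones much faster than esters and should cope with the two flanking quaternary carbons better than a phosphorus ylide.

Step 5
Reactants: 8 2-hydroxy-3-methoxybenzaldehyde (o-vanillin)
Product: 10 2,5-dihydroxy-3-methoxybenzaldehyde, via aryl sulfate 9 (not isolated)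
Conditions: K2S2O8, aq. NaOH, 15–20 °C; then aq. HCl, 80 °C
Reagents that add atoms: potassium peroxodisulfate, [K+].[K+].[O-]S(=O)(=O)OOS(=O)(=O)[O-]
Why: Elbs persulfate oxidation: the phenoxide attacks a peroxide oxygen through its free para carbon (both ortho positions are occupied) and the aryl sulfate is hydrolysed by acid to the hydroquinone.

Step 6
Reactants: 10 2,5-dihydroxy-3-methoxybenzaldehyde
Product: 11 3-methoxy-2,5-bis(methoxymethoxy)benzaldehyde
Conditions: MOMCl, i-Pr2NEt, CH2Cl2, 0 °C to rt
Reagents that add atoms: chloromethyl methyl ether, COCCl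
Why: O-alkylation of both phenols by the α-chloro ether (MOM protection); the acetals should survive the strong bases, organolithium, radical and low-valent metal steps that follow.

Step 7
Reactants: 7 methyl 2-[(1R)-1,3,3-trimethyl-2-methylidenecyclohexyl]acetate; 11 3-methoxy-2,5-bis(methoxymethoxy)benzaldehyde
Product: 13 methyl 3-hydroxy-3-[3-methoxy-2,5-bis(methoxymethoxy)phenyl]-2-[(1R)-1,3,3-trimethyl-2-methylidenecyclohexyl]propanoate (diastereomer mixture at C2 and C3), via lithium enolate 12 (not isolated)
Conditions: LiN(i-Pr)2, THF, −78 °C; then 11, −78 °C; aq. NH4Cl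
Reagents that add atoms: none
Why: Aldol addition of the ester lithium enolate to the non-enolisable aryl aldehyde forms C9–C11; the two new centres arise as a mixture and are both erased in steps 8 and 9.

Step 8
Reactants: 13 methyl 3-hydroxy-3-[3-methoxy-2,5-bis(methoxymethoxy)phenyl]-2-[(1R)-1,3,3-trimethyl-2-methylidenecyclohexyl]propanoate
Product: 14 methyl 3-[3-methoxy-2,5-bis(methoxymethoxy)phenyl]-3-oxo-2-[(1R)-1,3,3-trimethyl-2-methylidenecyclohexyl]propanoate
Conditions: Dess–Martin periodinane, NaHCO3, CH2Cl2, rt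
Reagents that add atoms: none
Why: Dess–Martin oxidation of the secondary benzylic alcohol to the β-keto ester under buffered conditions that leave the acetals and the alkene alone.

Step 9
Reactants: 14 methyl 3-[3-methoxy-2,5-bis(methoxymethoxy)phenyl]-3-oxo-2-[(1R)-1,3,3-trimethyl-2-methylidenecyclohexyl]propanoate
Product: 16 methyl (2Z)-3-[3-methoxy-2,5-bis(methoxymethoxy)phenyl]-3-[(trifluoromethanesulfonyl)oxy]-2-[(1S)-1,3,3-trimethyl-2-methylidenecyclohexyl]prop-2-enoate, via chelated lithium enolate 15 (not isolated)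
Conditions: LiN(SiMe3)2, THF, −78 to 0 °C; then PhNTf2, 0 °C to rt
Reagents that add atoms: N-phenylbis(trifluoromethanesulfonimide), O=S(=O)(N(c1ccccc1)S(=O)(=O)C(F)(F)F)C(F)(F)F
Why: Chelation-controlled enol triflate formation from a β-keto ester: lithium bridges the enolate oxygen and the ester carbonyl, so O-sulfonylation fixes the triflate oxygen cis to the ester (Z) and the aryl group cis to ring A.

Step 10
Reactants: 16 methyl (2Z)-3-[3-methoxy-2,5-bis(methoxymethoxy)phenyl]-3-[(trifluoromethanesulfonyl)oxy]-2-[(1S)-1,3,3-trimethyl-2-methylidenecyclohexyl]prop-2-enoate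
Product: 17 methyl (2Z)-3-chloro-3-[3-methoxy-2,5-bis(methoxymethoxy)phenyl]-2-[(1S)-1,3,3-trimethyl-2-methylidenecyclohexyl]prop-2-enoate
Conditions: Ni(OAc)2·4H2O (10 mol %), 1,5-cyclooctadiene, Zn (20 mol %), LiCl, DMA/THF, rt
Reagents that add atoms: lithium chloride, [Li+].[Cl-]
Why: Nickel-catalysed triflate-to-halide exchange of an enol triflate: oxidative addition of the activated C–O bond to low-valent nickel, triflate/chloride exchange and C–Cl reductive elimination should proceed with retention of alkene geometry.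

Step 11
Reactants: 17 methyl (2Z)-3-chloro-3-[3-methoxy-2,5-bis(methoxymethoxy)phenyl]-2-[(1S)-1,3,3-trimethyl-2-methylidenecyclohexyl]prop-2-enoate
Product: 19 (3Z)-1,4-dichloro-4-[3-methoxy-2,5-bis(methoxymethoxy)phenyl]-3-[(1S)-1,3,3-trimethyl-2-methylidenecyclohexyl]but-3-en-2-one, via lithium hemiketal alkoxide 18 (not isolated)
Conditions: ICH2Cl, MeLi·LiBr, THF, −78 °C; then AcOH, −78 °C to rt
Reagents that add atoms: chloroiodomethane, ClCI
Why: Carbenoid homologation of an ester to an α-chloro ketone: chloromethyllithium made in situ by iodine–lithium exchange adds once, the tetrahedral adduct holds at −78 °C and releases the ketone only on quench, and the vinyl chloride does not exchange.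

Step 12
Reactants: 19 (3Z)-1,4-dichloro-4-[3-methoxy-2,5-bis(methoxymethoxy)phenyl]-3-[(1S)-1,3,3-trimethyl-2-methylidenecyclohexyl]but-3-en-2-one
Product: 20 (1Z,4aS,8aS)-1-{chloro[3-methoxy-2,5-bis(methoxymethoxy)phenyl]methylidene}-5,5,8a-trimethyloctahydronaphthalen-2(1H)-one
Conditions: Bu3SnH (slow addition), AIBN (cat.), benzene, 80 °C, 0.01 M
Reagents that add atoms: none
Why: Bu3Sn• abstracts the α-keto chlorine of 19 (the vinyl C–Cl bond is far too strong to compete), the electrophilic α-keto radical at C7 adds to the electron-rich CH2 terminus C6 of the exocyclic alkene, and the tertiary C5 radical takes hydrogen from Bu3SnH, which carries the chain. The closest known reaction type is the tin hydride-mediated 6-endo cyclization of 2-oxohex-5-enyl (α-carbonyl) radicals onto 1,1-disubstituted alkenes. Ring B closes in the 6-endo-trig mode, because the 5-exo mode would need attack at C5, which is fully substituted and flanked by quaternary C4 and C10, and α-keto radicals prefer endo closure in any case. The new stereocentre C5 is set in the hydrogen transfer: the β face of the planar C5 radical is screened by the syn-axial methyls on C4 and C10, so hydrogen should arrive from the α face and give the trans ring fusion. The step needs cyclization to outrun direct reduction of the first radical, which high dilution and slow stannane addition secure, and it needs the chloroalkene geometry to survive, which it should because the C7 radical is cross-conjugated and never delocalises onto C9=C11, while the aryl group lies trans to the acyl side, out of reach of C7.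

Step 13
Reactants: 20 (1Z,4aS,8aS)-1-{chloro[3-methoxy-2,5-bis(methoxymethoxy)phenyl]methylidene}-5,5,8a-trimethyloctahydronaphthalen-2(1H)-one
Product: 21 (1E,4aS,8aS)-1-{chloro[3-methoxy-2,5-bis(methoxymethoxy)phenyl]methylidene}-5,5,8a-trimethyl-2-methylidenedecahydronaphthalene
Conditions: Ph3PCH3Br, KOtBu, THF, 0 °C to rt
Reagents that add atoms: methyltriphenylphosphonium bromide, C[P+](c1ccccc1)(c1ccccc1)c1ccccc1.[Br-]
Why: Wittig methylenation of the C8 ketone; the non-stabilised ylide should attack the carbonyl and not the fully substituted β-carbon C11 of the chloroenone.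

Step 14
Reactants: 21 (1E,4aS,8aS)-1-{chloro[3-methoxy-2,5-bis(methoxymethoxy)phenyl]methylidene}-5,5,8a-trimethyl-2-methylidenedecahydronaphthalene
Product: 22 (1E,2S,4aS,8aS)-1-{chloro[3-methoxy-2,5-bis(methoxymethoxy)phenyl]methylidene}-2,5,5,8a-tetramethyldecahydronaphthalene
Conditions: 2-nitrobenzenesulfonyl hydrazide, Et3N, CH2Cl2, rt
Reagents that add atoms: none
Why: Diimide reduction (concerted syn transfer of two hydrogens) should touch only the 1,1-disubstituted exocyclic alkene and not the tetrasubstituted chloroalkene, the C–Cl bond or the arene; hydrogen reaches C8 from the α face, away from the axial C10 methyl, which places the C8 methyl β (2S).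

Step 15
Reactants: 22 (1E,2S,4aS,8aS)-1-{chloro[3-methoxy-2,5-bis(methoxymethoxy)phenyl]methylidene}-2,5,5,8a-tetramethyldecahydronaphthalene
Product: 23 2-{(E)-chloro[(2S,4aS,8aS)-2,5,5,8a-tetramethyloctahydronaphthalen-1(2H)-ylidene]methyl}-6-methoxybenzene-1,4-diol
Conditions: ZnBr2, n-PrSH, CH2Cl2, 0 °C to rt, argon
Reagents that add atoms: none
Why: Lewis acid/thiol acetal exchange removes both MOM groups under conditions too mild to protonate the chloroalkene; argon keeps the free hydroquinone from oxidising to the quinone.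

**Compound list**

In 16–19 the ring descriptor changes from (1R) to (1S) by substituent priority only; the spatial arrangement is that of 7.

1 | 2,2,6-trimethylcyclohexan-1-one (racemic) | CC1CCCC(C)(C)C1=O | starting material
2 | allyl chloroformate | C=CCOC(=O)Cl | starting material
3 | lithium 2,6,6-trimethylcyclohex-1-en-1-olate | [Li+].[O-]C1=C(C)CCCC1(C)C | intermediate
4 | prop-2-en-1-yl 2,6,6-trimethylcyclohex-1-en-1-yl carbonate | C=CCOC(=O)OC1=C(C)CCCC1(C)C | intermediate
5 | (2R)-2,6,6-trimethyl-2-(prop-2-en-1-yl)cyclohexan-1-one | O=C1C(C)(C)CCC[C@@]1(CC=C)C | intermediate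
6 | methyl 2-[(1R)-1,3,3-trimethyl-2-oxocyclohexyl]acetate | O=C1C(C)(C)CCC[C@@]1(CC(=O)OC)C | intermediate
7 | methyl 2-[(1R)-1,3,3-trimethyl-2-methylidenecyclohexyl]acetate | C=C1C(C)(C)CCC[C@@]1(CC(=O)OC)C | intermediate
8 | 2-hydroxy-3-methoxybenzaldehyde (o-vanillin) | COc1cccc(C=O)c1O | starting material
9 | potassium 3-formyl-4-hydroxy-5-methoxyphenyl sulfate | COc1cc(OS(=O)(=O)[O-])cc(C=O)c1O.[K+] | intermediate
10 | 2,5-dihydroxy-3-methoxybenzaldehyde | COc1cc(O)cc(C=O)c1O | intermediate
11 | 3-methoxy-2,5-bis(methoxymethoxy)benzaldehyde | COc1cc(OCOC)cc(C=O)c1OCOC | intermediate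
12 | lithium 1-methoxy-2-[(1R)-1,3,3-trimethyl-2-methylidenecyclohexyl]ethen-1-olate (lithium enolate of 7) | [Li+].[O-]C(OC)=C[C@@]1(C)CCCC(C)(C)C1=C | intermediate
13 | methyl 3-hydroxy-3-[3-methoxy-2,5-bis(methoxymethoxy)phenyl]-2-[(1R)-1,3,3-trimethyl-2-methylidenecyclohexyl]propanoate (diastereomer mixture at C2 and C3) | COc1cc(OCOC)cc(C(O)C(C(=O)OC)[C@@]2(C)CCCC(C)(C)C2=C)c1OCOC | intermediate
14 | methyl 3-[3-methoxy-2,5-bis(methoxymethoxy)phenyl]-3-oxo-2-[(1R)-1,3,3-trimethyl-2-methylidenecyclohexyl]propanoate (epimers at C2) | COc1cc(OCOC)cc(C(=O)C(C(=O)OC)[C@@]2(C)CCCC(C)(C)C2=C)c1OCOC | intermediate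
15 | chelated lithium (Z)-enolate of 14 (enolate oxygen cis to the ester) | COc1cc(OCOC)cc(/C([O-])=C(/C(=O)OC)[C@@]2(C)CCCC(C)(C)C2=C)c1OCOC.[Li+] | intermediate
16 | methyl (2Z)-3-[3-methoxy-2,5-bis(methoxymethoxy)phenyl]-3-[(trifluoromethanesulfonyl)oxy]-2-[(1S)-1,3,3-trimethyl-2-methylidenecyclohexyl]prop-2-enoate | COc1cc(OCOC)cc(/C(OS(=O)(=O)C(F)(F)F)=C(/C(=O)OC)[C@@]2(C)CCCC(C)(C)C2=C)c1OCOC | intermediate
17 | methyl (2Z)-3-chloro-3-[3-methoxy-2,5-bis(methoxymethoxy)phenyl]-2-[(1S)-1,3,3-trimethyl-2-methylidenecyclohexyl]prop-2-enoate | COc1cc(OCOC)cc(/C(Cl)=C(/C(=O)OC)[C@@]2(C)CCCC(C)(C)C2=C)c1OCOC | intermediate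
18 | lithium hemiketal alkoxide from 17 and chloromethyllithium | COc1cc(OCOC)cc(/C(Cl)=C(/C([O-])(OC)CCl)[C@@]2(C)CCCC(C)(C)C2=C)c1OCOC.[Li+] | intermediate
19 | (3Z)-1,4-dichloro-4-[3-methoxy-2,5-bis(methoxymethoxy)phenyl]-3-[(1S)-1,3,3-trimethyl-2-methylidenecyclohexyl]but-3-en-2-one | COc1cc(OCOC)cc(/C(Cl)=C(/C(=O)CCl)[C@@]2(C)CCCC(C)(C)C2=C)c1OCOC | intermediate
20 | (1Z,4aS,8aS)-1-{chloro[3-methoxy-2,5-bis(methoxymethoxy)phenyl]methylidene}-5,5,8a-trimethyloctahydronaphthalen-2(1H)-one | COc1cc(OCOC)cc(/C(Cl)=C2/C(=O)CC[C@H]3C(C)(C)CCC[C@]23C)c1OCOC | intermediate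
21 | (1E,4aS,8aS)-1-{chloro[3-methoxy-2,5-bis(methoxymethoxy)phenyl]methylidene}-5,5,8a-trimethyl-2-methylidenedecahydronaphthalene | COc1cc(OCOC)cc(/C(Cl)=C2/C(=C)CC[C@H]3C(C)(C)CCC[C@]23C)c1OCOC | intermediate
22 | (1E,2S,4aS,8aS)-1-{chloro[3-methoxy-2,5-bis(methoxymethoxy)phenyl]methylidene}-2,5,5,8a-tetramethyldecahydronaphthalene | COc1cc(OCOC)cc(/C(Cl)=C2/[C@@H](C)CC[C@H]3C(C)(C)CCC[C@]23C)c1OCOC | intermediate
23 | 2-{(E)-chloro[(2S,4aS,8aS)-2,5,5,8a-tetramethyloctahydronaphthalen-1(2H)-ylidene]methyl}-6-methoxybenzene-1,4-diol | COc1cc(O)cc(/C(Cl)=C2/[C@@H](C)CC[C@H]3C(C)(C)CCC[C@]23C)c1O | target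

**Count**

Total steps: 15. Longest linear sequence: 13 (steps 1–4, then 7–15); the arene branch (steps 5–6) joins at step 7.

**Steps most likely to fail**

Step 10. Oxidative addition may stall at the crowded C11–O bond, or the alkene geometry may be lost through a nickel-bound intermediate. The fallback sets out from 16 and comes back at 17: stannylation with Me3SnSnMe3, Pd(PPh3)4 and LiCl would give the alkenylstannane methyl (2Z)-3-[3-methoxy-2,5-bis(methoxymethoxy)phenyl]-3-(trimethylstannyl)-2-[(1S)-1,3,3-trimethyl-2-methylidenecyclohexyl]prop-2-enoate F1, and tin–chlorine exchange with CuCl2, which proceeds with retention at the sp2 carbon, would deliver 17.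

Step 9. Deprotonation of the doubly flanked C9–H may be slow, or sulfonylation through a non-chelated enolate may erode the geometry. The fallback sets out from 14 and comes back at 17, bypassing 16 and making no new isolated compound: Vilsmeier-type deoxychlorination with (COCl)2 and DMF acts on the hydrogen-bonded enol, whose oxygen already lies cis to the ester, and replaces the activated oxygen by chloride through addition–elimination.

Step 11. The carbenoid may decompose faster than it adds to the shielded, twisted ester carbonyl, or it may add twice. The fallback sets out from 17 and comes back at 19: reduction with i-Bu2AlH would give the allylic alcohol (2Z)-3-chloro-3-[3-methoxy-2,5-bis(methoxymethoxy)phenyl]-2-[(1S)-1,3,3-trimethyl-2-methylidenecyclohexyl]prop-2-en-1-ol F2; oxidation with MnO2 would give the enal (2Z)-3-chloro-3-[3-methoxy-2,5-bis(methoxymethoxy)phenyl]-2-[(1S)-1,3,3-trimethyl-2-methylidenecyclohexyl]prop-2-enal F3; chloromethyllithium should add to this far more reactive carbonyl (acid quench at −78 °C) to give the chlorohydrin (3Z)-1,4-dichloro-4-[3-methoxy-2,5-bis(methoxymethoxy)phenyl]-3-[(1S)-1,3,3-trimethyl-2-methylidenecyclohexyl]but-3-en-2-ol F4; Dess–Martin oxidation would return to 19.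

**Further compounds**

F1 | step 10 | methyl (2Z)-3-[3-methoxy-2,5-bis(methoxymethoxy)phenyl]-3-(trimethylstannyl)-2-[(1S)-1,3,3-trimethyl-2-methylidenecyclohexyl]prop-2-enoate | COc1cc(OCOC)cc(/C([Sn](C)(C)C)=C(/C(=O)OC)[C@@]2(C)CCCC(C)(C)C2=C)c1OCOC
F0 | step 9 | none | none
F2 | step 11 | (2Z)-3-chloro-3-[3-methoxy-2,5-bis(methoxymethoxy)phenyl]-2-[(1S)-1,3,3-trimethyl-2-methylidenecyclohexyl]prop-2-en-1-ol | COc1cc(OCOC)cc(/C(Cl)=C(/CO)[C@@]2(C)CCCC(C)(C)C2=C)c1OCOC
F3 | step 11 | (2Z)-3-chloro-3-[3-methoxy-2,5-bis(methoxymethoxy)phenyl]-2-[(1S)-1,3,3-trimethyl-2-methylidenecyclohexyl]prop-2-enal | COc1cc(OCOC)cc(/C(Cl)=C(/C=O)[C@@]2(C)CCCC(C)(C)C2=C)c1OCOC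
F4 | step 11 | (3Z)-1,4-dichloro-4-[3-methoxy-2,5-bis(methoxymethoxy)phenyl]-3-[(1S)-1,3,3-trimethyl-2-methylidenecyclohexyl]but-3-en-2-ol (epimers at C2) | COc1cc(OCOC)cc(/C(Cl)=C(/C(O)CCl)[C@@]2(C)CCCC(C)(C)C2=C)c1OCOC
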